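**Assumptions (one line each)**
- Stereochemistry read from the SMILES: flavanone C2 is R; the cyclohexene is all-trans (exo-type), with the carbon bearing the flavanone aryl R, the carbon bearing the aroyl group R, and the carbon bearing the dihydroxyphenyl group S, i.e. (1R,5S,6R) in the name of 21.
- The exo-selective Morus alba Diels–Alderase MaDA-3 is not a catalogue item; it is made by recombinant expression and treated as a catalyst.
- The sense of induction of the Rh ligand in Step 4 is assigned by analogy with Rh/biaryl-bisphosphine additions to cyclic enones; confirm by chiral HPLC/CD and use the ligand antipode if it is reversed.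

**Retrosynthetic overview**
1. Target ⇒ intermolecular exo-selective [4+2] between a free (2R)-flavanone dehydroprenyl diene and 2,4,2',4'-tetrahydroxychalcone, catalysed by a Diels–Alderase; the cyclohexene is formed last and its three stereocentres are set together.
2. Flavanone diene ⇒ neutral Stille coupling of a dienylstannane onto a TBS-protected (2R)-5'-bromoflavanone, then buffered desilylation.
3. Bromoflavanone ⇒ Rh-catalysed asymmetric 1,4-addition of an arylboronic acid to 7-silyloxychromone (first stereocentre, C2).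
4. Chalcone ⇒ Claisen–Schmidt condensation of MOM-protected 2',4'-dihydroxyacetophenone and 2,4-dihydroxybenzaldehyde.
5. Ring order: the chromone pyranone is purchased preformed, then C2 is set, then the cyclohexene is built by the enzymatic Diels–Alder.

**Route**

Step 1
Reactants: 1, 4,6-dibromobenzene-1,3-diol; 2, tert-butyldimethylsilyl chloride
Product: 3, 1,5-dibromo-2,4-bis(tert-butyldimethylsilyloxy)benzene
Conditions: TBSCl (2.4 eq), imidazole (5 eq), DMF, 0 °C → rt
Reagents that add atoms: TBSCl, CC(C)(C)[Si](C)(C)Cl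
Why: Standard O-silylation of phenols; TBS is chosen because it can be removed at the end with buffered fluoride without touching the diene or the flavanone stereocentre.

Step 2
Reactants: 3; 4, triisopropyl borate
Product: 5, [5-bromo-2,4-bis(tert-butyldimethylsilyloxy)phenyl]boronic acid
Conditions: B(OiPr)3 (1.3 eq) present, n-BuLi (1.05 eq) added at −78 °C, THF/toluene (in situ quench); → −20 °C; aq. NH4Cl
Reagents that add atoms: triisopropyl borate, CC(C)OB(OC(C)C)OC(C)C; water, O
Why: Mono Br–Li exchange on the symmetric dibromide with immediate borate trapping (lithiation–borylation) outruns retro-Brook silyl migration and leaves the second bromide as the later coupling handle.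

Step 3
Reactants: 6, 7-hydroxy-4H-chromen-4-one; 2, TBSCl
Product: 7, 7-(tert-butyldimethylsilyloxy)-4H-chromen-4-one
Conditions: TBSCl (1.2 eq), imidazole, CH2Cl2/DMF, rt
Reagents that add atoms: TBSCl, CC(C)(C)[Si](C)(C)Cl
Why: Phenol silylation masks the acidic 7-OH so it cannot quench the aryl-rhodium species in the next step.

Step 4
Reactants: 7; 5 (2.0 eq)
Product: 8, (2R)-2-[5-bromo-2,4-bis(tert-butyldimethylsilyloxy)phenyl]-7-(tert-butyldimethylsilyloxy)-2,3-dihydro-4H-chromen-4-one
Conditions: [Rh(OH)(cod)]2 (2.5 mol%), (R)-MeO-F12-BIPHEP (5.5 mol%), toluene/H2O 10:1, 30 °C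
Reagents that add atoms: none (aryl from 5, C3–H from water)
Why: Hayashi–Miyaura-type Rh-catalysed asymmetric 1,4-addition, in which the chiral bisphosphine selects the enone face and sets C2 as R, while the neutral conditions avoid retro-oxa-Michael opening and leave the Ar–Br intact.

Step 5
Reactants: 9, (E)-1,2-bis(tributylstannyl)ethene (2.5 eq); 10, 2-bromopropene
Product: 11, tributyl[(1E)-3-methylbuta-1,3-dien-1-yl]stannane
Conditions: Pd(PPh3)4 (3 mol%), toluene, 80 °C, sealed tube; Kugelrohr distillation from excess 9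
Reagents that add atoms: none
Why: Mono-Stille coupling is stereoretentive at the alkenyl–tin carbon, so the E geometry of 9 is carried into the diene, and excess distannane suppresses double coupling.

Step 6
Reactants: 8; 11 (1.5 eq)
Product: 12, (2R)-2-{2,4-bis(tert-butyldimethylsilyloxy)-5-[(1E)-3-methylbuta-1,3-dien-1-yl]phenyl}-7-(tert-butyldimethylsilyloxy)-2,3-dihydro-4H-chromen-4-one
Conditions: Pd(P-t-Bu3)2 (5 mol%), toluene, 80 °C, dark, no fluoride or base; Et3N-deactivated silica
Reagents that add atoms: none
Why: Stille coupling with a bulky electron-rich phosphine engages the hindered, electron-rich aryl bromide under strictly neutral conditions, so the silyl ethers and the base-labile C2 stereocentre are untouched and the diene stays E.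

Step 7
Reactants: 12
Product: 13, (2R)-2-{2,4-dihydroxy-5-[(1E)-3-methylbuta-1,3-dien-1-yl]phenyl}-7-hydroxy-2,3-dihydro-4H-chromen-4-one
Conditions: TBAF (3.3 eq)/AcOH (3.6 eq), THF, 0 °C, 30 min; pH 6.5 phosphate work-up; use at once
Reagents that add atoms: none
Why: Acetic-acid-buffered fluoride cleaves the three aryl silyl ethers at near-neutral pH, avoiding both acid-induced diene cyclisation and phenoxide-driven ring opening (epimerisation) of the flavanone.

Step 8
Reactants: 14, 1-(2,4-dihydroxyphenyl)ethan-1-one; 15, chloromethyl methyl ether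
Product: 16, 1-[2-hydroxy-4-(methoxymethoxy)phenyl]ethan-1-one
Conditions: MOMCl (1.1 eq), K2CO3, acetone, 0 °C → rt
Reagents that add atoms: MOMCl, COCCl
Why: Williamson-type alkylation is selective for the 4-OH because the 2-OH is hydrogen-bonded to the ketone.

Step 9
Reactants: 17, 2,4-dihydroxybenzaldehyde; 15, MOMCl
Product: 18, 2,4-bis(methoxymethoxy)benzaldehyde
Conditions: NaH (2.5 eq), MOMCl (2.5 eq), DMF, 0 °C → rt
Reagents that add atoms: MOMCl, COCCl
Why: Full deprotonation with NaH overrides the chelation of the 2-OH so both phenols are alkylated, giving an aldehyde that tolerates the hydroxide-mediated condensation.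

Step 10
Reactants: 16; 18
Product: 19, (2E)-3-[2,4-bis(methoxymethoxy)phenyl]-1-[2-hydroxy-4-(methoxymethoxy)phenyl]prop-2-en-1-one
Conditions: KOH (aq.), EtOH, rt, 24 h; acidify to pH 5 at 0 °C
Reagents that add atoms: none
Why: Claisen–Schmidt aldol condensation with E1cB dehydration gives the thermodynamically favoured E-chalcone, and MOM ethers are stable to hydroxide.

Step 11
Reactants: 19
Product: 20, (2E)-1,3-bis(2,4-dihydroxyphenyl)prop-2-en-1-one (2,4,2',4'-tetrahydroxychalcone)
Conditions: 3 M HCl, MeOH, 40 °C, dark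
Reagents that add atoms: none
Why: Mild acid hydrolysis of the three MOM acetals, kept cool and dark to limit E/Z isomerisation and flavylium or flavanone formation.

Step 12
Reactants: 13; 20 (1.2 eq)
Product: 21, (2R)-2-{5-[(1R,5S,6R)-6-(2,4-dihydroxybenzoyl)-5-(2,4-dihydroxyphenyl)-3-methylcyclohex-2-en-1-yl]-2,4-dihydroxyphenyl}-7-hydroxy-2,3-dihydro-4H-chromen-4-one (CID 11157778)
Conditions: MaDA-3 (recombinant FAD-dependent Diels–Alderase, Morus alba), 20 mM Tris-HCl pH 7.5, 5% DMSO, 30 °C, dark, 6–12 h; EtOAc extraction, RP-HPLC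
Reagents that add atoms: none
Why: Enzyme-catalysed intermolecular [4+2] cycloaddition, in which the exo-selective Diels–Alderase gives the all-trans cyclohexene with the natural-series (3''R,4''R,5''S) configuration, while the E-chalcone geometry fixes the trans aroyl/aryl relationship and the "ortho" regiochemistry places the aroyl carbon next to the aryl-bearing diene terminus.

**Compound list**

1 | 4,6-dibromobenzene-1,3-diol | Oc1cc(O)c(Br)cc1Br | starting material
2 | tert-butyldimethylsilyl chloride | CC(C)(C)[Si](C)(C)Cl | starting material (reagent)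
3 | 1,5-dibromo-2,4-bis(tert-butyldimethylsilyloxy)benzene | CC(C)(C)[Si](C)(C)Oc1cc(O[Si](C)(C)C(C)(C)C)c(Br)cc1Br | intermediate
4 | triisopropyl borate | CC(C)OB(OC(C)C)OC(C)C | starting material (reagent)
5 | [5-bromo-2,4-bis(tert-butyldimethylsilyloxy)phenyl]boronic acid | OB(O)c1cc(Br)c(O[Si](C)(C)C(C)(C)C)cc1O[Si](C)(C)C(C)(C)C | intermediate
6 | 7-hydroxy-4H-chromen-4-one | O=c1ccoc2cc(O)ccc12 | starting material
7 | 7-(tert-butyldimethylsilyloxy)-4H-chromen-4-one | O=c1ccoc2cc(O[Si](C)(C)C(C)(C)C)ccc12 | intermediate
8 | (2R)-2-[5-bromo-2,4-bis(TBSO)phenyl]-7-(TBSO)-chroman-4-one | Brc1cc([C@H]2CC(=O)c3ccc(O[Si](C)(C)C(C)(C)C)cc3O2)c(O[Si](C)(C)C(C)(C)C)cc1O[Si](C)(C)C(C)(C)C | intermediate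
9 | (E)-1,2-bis(tributylstannyl)ethene | CCCC[Sn](CCCC)(CCCC)/C=C/[Sn](CCCC)(CCCC)CCCC | starting material
10 | 2-bromopropene | C=C(C)Br | starting material
11 | tributyl[(1E)-3-methylbuta-1,3-dien-1-yl]stannane | CCCC[Sn](CCCC)(CCCC)/C=C/C(C)=C | intermediate
12 | (2R)-2-{2,4-bis(TBSO)-5-[(1E)-3-methylbuta-1,3-dienyl]phenyl}-7-(TBSO)-chroman-4-one | C=C(C)/C=C/c1cc([C@H]2CC(=O)c3ccc(O[Si](C)(C)C(C)(C)C)cc3O2)c(O[Si](C)(C)C(C)(C)C)cc1O[Si](C)(C)C(C)(C)C | intermediate
13 | (2R)-2-{2,4-dihydroxy-5-[(1E)-3-methylbuta-1,3-dienyl]phenyl}-7-hydroxychroman-4-one | C=C(C)/C=C/c1cc([C@H]2CC(=O)c3ccc(O)cc3O2)c(O)cc1O | intermediate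
14 | 1-(2,4-dihydroxyphenyl)ethan-1-one | CC(=O)c1ccc(O)cc1O | starting material
15 | chloromethyl methyl ether | COCCl | starting material (reagent)
16 | 1-[2-hydroxy-4-(methoxymethoxy)phenyl]ethan-1-one | CC(=O)c1ccc(OCOC)cc1O | intermediate
17 | 2,4-dihydroxybenzaldehyde | O=Cc1ccc(O)cc1O | starting material
18 | 2,4-bis(methoxymethoxy)benzaldehyde | O=Cc1ccc(OCOC)cc1OCOC | intermediate
19 | (2E)-3-[2,4-bis(methoxymethoxy)phenyl]-1-[2-hydroxy-4-(methoxymethoxy)phenyl]prop-2-en-1-one | O=C(/C=C/c1ccc(OCOC)cc1OCOC)c1ccc(OCOC)cc1O | intermediate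
20 | (2E)-1,3-bis(2,4-dihydroxyphenyl)prop-2-en-1-one | O=C(/C=C/c1ccc(O)cc1O)c1ccc(O)cc1O | intermediate
21 | CID 11157778 | CC1=C[C@@H](c2cc([C@H]3CC(=O)c4ccc(O)cc4O3)c(O)cc2O)[C@H](C(=O)c2ccc(O)cc2O)[C@@H](c2ccc(O)cc2O)C1 | target

**Totals**
- Total steps: 12.
- Longest linear sequence: 6 steps (1 → 2 → 4 → 6 → 7 → 12).

**Three steps most likely to fail, with fallbacks**
1. Step 12 (enzymatic Diels–Alder): the unnatural (2R)-flavanone diene may be a poor substrate, or C2 may epimerise in buffer. Fallback: a non-enzymatic, chiral borate-templated Diels–Alder (VANOL or BINOL with B(OPh)3) between silyl-protected diene 12 and the 2'-hydroxychalcone with its other phenols acetylated, followed by chromatographic isolation of the exo adduct and mild global deprotection.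
2. Step 4 (Rh 1,4-addition): the ortho-silyloxy arylboronic acid may add slowly or protodeboronate. Fallback: form the C2–O bond instead of the C2–aryl bond, by cinchona-thiourea-catalysed intramolecular oxa-Michael cyclisation of the alkylidene β-keto allyl ester made from silyl-protected 5-bromo-2,4-dihydroxybenzaldehyde, then neutral Pd(0) deallylative decarboxylation.
3. Step 6 (fluoride-free Stille on a hindered, electron-rich aryl bromide): Fallback: Heck coupling of 8 with 2-methylbut-3-en-2-ol (mild bicarbonate/Jeffery conditions) to the tertiary allylic alcohol, then Burgess dehydration to the diene.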